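## Retrosynthetic overview

- **Numbering and key feature.** Ring A is C1(Me)=C2–C3(OH)–C4(Br)–C5(Me)2–C6(spiro); ring B is C6–C7H2–C8(Br)=C9(Me)–C10H2–C11H2. The plan rests on the C3 carbinol of ring A, which lies between C4–Br and the C1=C2 alkene. With that alkene moved to the exocyclic C1=CH2 position, C3–OH is homoallylic and C2–C3 is the bond a type-two carbonyl-ene reaction makes.
- **Late disconnections.** Alkene shift (C1=CH2 to C1=C2). C2–C3 by ene closure of the C3 aldehyde onto the isopropenyl group on C6. C4–Br by amine-catalysed α-bromination.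
- **C5–C6.** The bond between the two quaternary carbons comes from an Ireland–Claisen rearrangement of a ring-B prenyl ester. The carboxyl group then becomes the isopropenyl group, and the vinyl group becomes C4H2–C3HO.
- **Ring B is (R)-carvone.** Its C6 centre sets C8–O. The C8 silyl ether steers the [3,3] shift at the then planar C6. C8 finally becomes C8(Br)=C9(Me) by way of enone, enol triflate and nickel-catalysed bromide exchange.
- **Order of rings.** Ring B comes from the chiral pool; ring A is closed last.

Key step: step 16

**Assumption:** the (2R,5R) amine catalyst of step 15 is taken to deliver bromine to the enamine face that gives (4S), as phenyl shielding of the E-enamine predicts.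

**Remark 1:** the C6 centre of 5–9 is erased in step 6, so its epimerisation in steps 4 and 5 does not matter. The descriptor at C6 changes from R to S in step 8 only because the substituent priorities change.

**Remark 2:** 14–19 contain a 3,3,4,4-tetrasubstituted hexa-1,5-diene. They are kept at or below 25 °C and away from divalent palladium, either of which could start a Cope rearrangement across C5–C6.

**Remark 3:** the brominating dienone of step 15 is a known reagent made by brominating 4-bromo-2,6-di-tert-butylphenol. It is not counted as a step.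

## Route

Step 1
Reactants: 1 (R)-(−)-carvone
Product: 2 (−)-cis-carveol [(6R,8R); (1R,5R)-2-methyl-5-(prop-1-en-2-yl)cyclohex-2-en-1-ol]
Conditions: NaBH4, CeCl3·7H2O, MeOH, 0 °C
Reagents that add atoms: none
Why: Luche reduction is 1,2-selective, and axial hydride delivery to the half-chair that holds the isopropenyl group equatorial places the new C8 hydroxyl cis to the C6 substituent (8R).

Step 2
Reactants: 2 (−)-cis-carveol
Product: 3 cis-carveol tert-butyldimethylsilyl ether (6R,8R)
Conditions: TBSCl, imidazole, DMF, 23 °C
Reagents that add atoms: tert-butyldimethylsilyl chloride CC(C)(C)[Si](C)(C)Cl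
Why: Imidazole-promoted silylation of a secondary allylic alcohol is routine and installs the bulky group at C8 that later steers the rearrangement.

Step 3
Reactants: 3 cis-carveol tert-butyldimethylsilyl ether
Product: 5 methyl ketone 1-[(1R,5R)-5-(tert-butyldimethylsilyloxy)-4-methylcyclohex-3-en-1-yl]ethanone, via side-chain diol 4 (not isolated)
Conditions: OsO4 (2 mol %), NaIO4, 2,6-lutidine, dioxane/H2O, 23 °C
Reagents that add atoms: osmium tetroxide O=[Os](=O)(=O)=O (oxygen carrier); sodium periodate [Na+].[O-]I(=O)(=O)=O (terminal oxygen source)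
Why: Lemieux–Johnson cleavage: osmylation follows steric access and takes the open 1,1-disubstituted alkene rather than the ring alkene, which is trisubstituted and flanked by the allylic silyl ether, and periodate cleaves diol 4 in the same flask.

Step 4
Reactants: 5 methyl ketone
Product: 7 (1R,5R)-5-(tert-butyldimethylsilyloxy)-4-methylcyclohex-3-ene-1-carboxylic acid, via tribromomethyl ketone 6 (not isolated)
Conditions: Br2, NaOH, dioxane/H2O, 0 °C; then 1 M HCl to pH 3
Reagents that add atoms: bromine BrBr (bromine atoms of 6 only); sodium hydroxide [Na+].[OH-] (carboxyl oxygen)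
Why: Haloform reaction: the methyl group is brominated three times under base and hydroxide then expels tribromomethanide, a sequence that leaves trisubstituted ring alkenes and silyl ethers untouched.

Step 5
Reactants: 7 ring-B carboxylic acid; 8 3-methylbut-2-en-1-ol (prenol)
Product: 9 prenyl ester of 7
Conditions: DCC, DMAP (cat.), CH2Cl2, 0 to 23 °C
Reagents that add atoms: none
Why: Steglich esterification couples the secondary acid and the primary allylic alcohol under neutral conditions without allylic transposition.

Step 6
Reactants: 9 prenyl ester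
Product: 12 (6R,8R)-acid [(1R,5R)-5-(tert-butyldimethylsilyloxy)-4-methyl-1-(2-methylbut-3-en-2-yl)cyclohex-3-ene-1-carboxylic acid; CO2H cis to C8–O], via silyl ketene acetal 10 (not isolated), via trimethylsilyl ester 11 (not isolated)
Conditions: LDA, THF, −78 °C; TMSCl, −78 to 23 °C, then 65 °C; 1 M HCl, 23 °C
Reagents that add atoms: chlorotrimethylsilane C[Si](C)(C)Cl (silicon of 10 and 11 only)
Why: Ireland–Claisen rearrangement, which is known to join two fully substituted carbons in prenyl cyclohexenecarboxylates, forms C5–C6; C6 is planar in 10 and is set by C8, because allylic 1,2-strain with the C9 methyl group holds the silyloxy group pseudoaxial and 1,3-syn to one face of the ketene acetal, so the prenyl terminus bonds to the other face and the carboxyl group ends up cis to C8–O.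

Step 7
Reactants: 12 rearranged acid
Product: 13 methyl ketone (6R,8R) with acetyl and 2-methylbut-3-en-2-yl groups on C6
Conditions: MeLi (3 equiv), Et2O, 0 to 23 °C; inverse quench into ice-water
Reagents that add atoms: methyllithium [Li]C
Why: Methyllithium adds once to the lithium carboxylate and stops at the dilithium gem-diolate, which collapses to the methyl ketone only on quenching, a method that serves well for acids on quaternary carbons.

Step 8
Reactants: 13 methyl ketone
Product: 14 silyl ether (6S,8R) with isopropenyl and 2-methylbut-3-en-2-yl groups on C6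
Conditions: Cp2Ti(μ-CH2)(μ-Cl)AlMe2 (Tebbe reagent), pyridine (cat.), toluene/THF, −40 to 23 °C
Reagents that add atoms: Tebbe reagent C[Al](C)C[Ti](Cl)(C1C=CC=C1)C1C=CC=C1 (cyclopentadienyl rings drawn sigma-bonded)
Why: Tebbe methylenation: the small, weakly basic titanium methylidene converts hindered and enolisable ketones at or below room temperature, where a Wittig reagent would need heat that the 1,5-diene product should not see.

Step 9
Reactants: 14 silyl ether
Product: 15 allylic alcohol (1R,5S)-2-methyl-5-(2-methylbut-3-en-2-yl)-5-(prop-1-en-2-yl)cyclohex-2-en-1-ol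
Conditions: Bu4NF, THF, 23 °C
Reagents that add atoms: none
Why: Fluoride cleaves the silyl ether selectively and nothing else in the hydrocarbon framework responds to Bu4NF.

Step 10
Reactants: 15 allylic alcohol
Product: 16 enone (5S)-2-methyl-5-(2-methylbut-3-en-2-yl)-5-(prop-1-en-2-yl)cyclohex-2-en-1-one
Conditions: Dess–Martin periodinane, CH2Cl2, 0 to 23 °C
Reagents that add atoms: none
Why: Dess–Martin oxidation of the allylic alcohol gives the enone under mild conditions and erases the C8 relay centre once C6 is in place.

Step 11
Reactants: 16 enone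
Product: 18 tetrasubstituted enol triflate C8(OTf)=C9(Me) (6S), via lithium enolate 17 (not isolated)
Conditions: LiBH(s-Bu)3, THF, −78 °C; PhNTf2, −78 to 0 °C
Reagents that add atoms: lithium tri-sec-butylborohydride [Li+].CCC(C)[BH-](C(C)CC)C(C)CC (hydride; lithium of 17 only); N-phenylbis(trifluoromethanesulfonimide) O=S(=O)(N(c1ccccc1)S(=O)(=O)C(F)(F)F)C(F)(F)F
Why: The bulky borohydride reduces β-unsubstituted cyclohexenones in the 1,4-sense, so the enolate is generated regiospecifically across C8–C9 and O-triflation fixes the tetrasubstituted double bond where the target needs it.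

Step 12
Reactants: 18 enol triflate
Product: 19 bromoalkene (4S)-2-bromo-1-methyl-4-(2-methylbut-3-en-2-yl)-4-(prop-1-en-2-yl)cyclohex-1-ene
Conditions: Ni(cod)2 (10 mol %), LiBr, DMA/THF, 23 °C
Reagents that add atoms: lithium bromide [Li+].[Br-]
Why: Nickel-catalysed enol triflate–halide exchange (oxidative addition of zerovalent nickel into C–OTf, anion exchange with bromide, reductive elimination) keeps the alkene position and runs at room temperature without touching unactivated alkenes.

Step 13
Reactants: 19 bromoalkene
Product: 21 primary alcohol 3-[(1S)-3-bromo-4-methyl-1-(prop-1-en-2-yl)cyclohex-3-en-1-yl]-3-methylbutan-1-ol, via trialkylborane 20 (not isolated)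
Conditions: Sia2BH (from BH3·THF and 2-methylbut-2-ene), THF, 0 °C; NaOH, H2O2, 0 to 23 °C
Reagents that add atoms: disiamylborane CC(C)C(C)BC(C)C(C)C (boron of 20 only); hydrogen peroxide OO
Why: Hydroboration–oxidation: disiamylborane strongly prefers a monosubstituted alkene over a 1,1-disubstituted one, the isopropenyl group is moreover wedged between C5 and C6 and the bromoalkene is inert, so boron goes to terminal C3 only.

Step 14
Reactants: 21 primary alcohol
Product: 22 aldehyde 3-[(1S)-3-bromo-4-methyl-1-(prop-1-en-2-yl)cyclohex-3-en-1-yl]-3-methylbutanal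
Conditions: Dess–Martin periodinane, CH2Cl2, 0 to 23 °C
Reagents that add atoms: none
Why: Dess–Martin oxidation stops cleanly at the aldehyde and its mild medium does not trigger a premature ene or Prins reaction.

Step 15
Reactants: 22 aldehyde
Product: 23 α-bromo aldehyde (4S,6S) [(2S)-2-bromo-3-[(1S)-3-bromo-4-methyl-1-(prop-1-en-2-yl)cyclohex-3-en-1-yl]-3-methylbutanal]
Conditions: (2R,5R)-2,5-diphenylpyrrolidine (20 mol %), PhCO2H (20 mol %), 4,4-dibromo-2,6-di-tert-butylcyclohexa-2,5-dienone, CH2Cl2/pentane, −24 °C; cold filtration through silica, used at once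
Reagents that add atoms: 4,4-dibromo-2,6-di-tert-butylcyclohexa-2,5-dienone CC(C)(C)C1=CC(Br)(Br)C=C(C(C)(C)C)C1=O
Why: Enamine-catalysed asymmetric α-bromination, known for β-branched aldehydes up to 3,3-dimethylbutanal: the C2-symmetric amine shields one face of the E-enamine and so sets C4 as (S) independently of C6, while the dienone is too mild a bromine donor to attack the isopropenyl group.

Step 16
Reactants: 23 α-bromo aldehyde
Product: 25 exocyclic-methylene trans-bromohydrin (3S,4S,6S) [(2S,3S,6S)-2,8-dibromo-1,1,9-trimethyl-5-methylidenespiro[5.5]undec-8-en-3-ol], via aluminium alkoxide 24 (not isolated)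
Conditions: MeAl(OAr)2 [MABR, Ar = 4-bromo-2,6-di-tert-butylphenyl; 2 equiv, from Me3Al and ArOH, CH2Cl2, 23 °C], CH2Cl2, −78 to −40 °C; 1 M HCl
Reagents that add atoms: MABR C[Al](Oc1c(cc(Br)cc1C(C)(C)C)C(C)(C)C)Oc1c(cc(Br)cc1C(C)(C)C)C(C)(C)C (aluminium aryloxide part of 24 only)
Why: Proposed new method: the aldehyde oxygen binds the bulky aluminium aryloxide, the terminal isopropenyl carbon C2 attacks C3 while charge builds at tertiary C1, and a hydrogen of the C1 methyl group is relayed to oxygen, which leaves the exocyclic methylene and, after loss of methane, alkoxide 24; an α-bromo aldehyde has not served as the enophile before, but bromine only raises the electrophilicity of C3 and the reagent is neither a base nor a bromide acceptor at −78 °C. The closest known reaction type is the aluminium-promoted type-two intramolecular carbonyl-ene cyclisation of 2-substituted 5-methylhex-5-enals to 2-substituted 5-methylenecyclohexanols, in which Me2AlCl reacts through a closed transition state with axial oxygen (cis alcohol) and bulky aryloxides such as MABR through one with equatorial oxygen (trans alcohol). Ring A closes in a 6-exo-trig mode at the carbonyl group with the tether on the central ene carbon C1, and the two quaternary carbons C5 and C6 keep the chain folded. C3 is controlled by C4: in the chair the C4–Br bond is equatorial and antiperiplanar to the forming C2–C3 bond (an axial bromine would face the axial ring-B methylene on C6), and the O–Al unit takes the equatorial site because the axial one is syn-axial to a C5 methyl group, so hydroxyl and bromine come out trans. For this reason Me2AlCl, whose concerted hydrogen transfer needs axial oxygen and would favour the C3 epimer, is replaced by MABR. The step needs the isopropenyl group to react rather than the C8=C9 bromoalkene, which is deactivated by bromine and cannot reach C3, and it needs C4 to hold its configuration, which low temperature and the absence of base secure; any proton loss from C2 instead of the methyl group gives 26 directly and is harmless.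

Step 17
Reactants: 25 exocyclic-methylene trans-bromohydrin
Product: 26 target (3S,4S,6S) [(2S,3S,6S)-2,8-dibromo-1,1,5,9-tetramethylspiro[5.5]undeca-4,8-dien-3-ol]
Conditions: Co(salen)Cl [salen = N,N′-bis(3,5-di-tert-butylsalicylidene)cyclohexane-1,2-diamine dianion] (5 mol %), PhSiH3 (10 mol %), benzene, 23 °C
Reagents that add atoms: none
Why: Cobalt-hydride hydrogen-atom-transfer isomerisation: reversible H-atom addition to the methylene carbon gives the tertiary C1 radical, which can give back a hydrogen only from its methyl group or from C2 because C6 is quaternary, so the more stable trisubstituted C1=C2 alkene accumulates under neutral conditions that spare the bromohydrin and cannot walk on to a ketone.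

## Compound list

1 | (R)-(−)-carvone | CC(=C)[C@@H]1CC=C(C)C(=O)C1 | starting material
2 | (−)-cis-carveol (6R,8R) | CC(=C)[C@@H]1CC=C(C)[C@H](O)C1 | intermediate
3 | cis-carveol TBS ether | CC(=C)[C@@H]1CC=C(C)[C@H](O[Si](C)(C)C(C)(C)C)C1 | intermediate
4 | side-chain diol (epimers at the new carbinol carbon) | CC(O)(CO)[C@@H]1CC=C(C)[C@H](O[Si](C)(C)C(C)(C)C)C1 | intermediate
5 | ring-B methyl ketone | CC(=O)[C@@H]1CC=C(C)[C@H](O[Si](C)(C)C(C)(C)C)C1 | intermediate
6 | tribromomethyl ketone | BrC(Br)(Br)C(=O)[C@@H]1CC=C(C)[C@H](O[Si](C)(C)C(C)(C)C)C1 | intermediate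
7 | ring-B carboxylic acid | OC(=O)[C@@H]1CC=C(C)[C@H](O[Si](C)(C)C(C)(C)C)C1 | intermediate
8 | 3-methylbut-2-en-1-ol | CC(C)=CCO | starting material
9 | prenyl ester | CC(C)=CCOC(=O)[C@@H]1CC=C(C)[C@H](O[Si](C)(C)C(C)(C)C)C1 | intermediate
10 | trimethylsilyl ketene acetal (both geometries, 8R) | CC(C)=CCOC(O[Si](C)(C)C)=C1CC=C(C)[C@H](O[Si](C)(C)C(C)(C)C)C1 | intermediate
11 | trimethylsilyl ester of 12 | C[Si](C)(C)OC(=O)[C@]1(C(C)(C)C=C)CC=C(C)[C@H](O[Si](C)(C)C(C)(C)C)C1 | intermediate
12 | rearranged acid (6R,8R) | OC(=O)[C@]1(C(C)(C)C=C)CC=C(C)[C@H](O[Si](C)(C)C(C)(C)C)C1 | intermediate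
13 | quaternary methyl ketone (6R,8R) | CC(=O)[C@]1(C(C)(C)C=C)CC=C(C)[C@H](O[Si](C)(C)C(C)(C)C)C1 | intermediate
14 | isopropenyl silyl ether (6S,8R) | CC(=C)[C@]1(C(C)(C)C=C)CC=C(C)[C@H](O[Si](C)(C)C(C)(C)C)C1 | intermediate
15 | allylic alcohol (6S,8R) | CC(=C)[C@]1(C(C)(C)C=C)CC=C(C)[C@H](O)C1 | intermediate
16 | 5,5-disubstituted carvone-type enone (6S) | CC(=C)[C@]1(C(C)(C)C=C)CC=C(C)C(=O)C1 | intermediate
17 | lithium enolate | CC(=C)[C@]1(C(C)(C)C=C)CCC(C)=C([O-])C1.[Li+] | intermediate
18 | enol triflate | CC(=C)[C@]1(C(C)(C)C=C)CCC(C)=C(OS(=O)(=O)C(F)(F)F)C1 | intermediate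
19 | ring-B bromoalkene | CC(=C)[C@]1(C(C)(C)C=C)CCC(C)=C(Br)C1 | intermediate
20 | disiamyl(alkyl)borane | CC(=C)[C@]1(C(C)(C)CCB(C(C)C(C)C)C(C)C(C)C)CCC(C)=C(Br)C1 | intermediate
21 | primary alcohol | CC(=C)[C@]1(C(C)(C)CCO)CCC(C)=C(Br)C1 | intermediate
22 | aldehyde | CC(=C)[C@]1(C(C)(C)CC=O)CCC(C)=C(Br)C1 | intermediate
23 | α-bromo aldehyde (4S,6S), ene precursor | O=C[C@@H](Br)C(C)(C)[C@@]1(C(C)=C)CCC(C)=C(Br)C1 | intermediate
24 | aluminium alkoxide of 25 | C=C1C[C@H](O[Al](Oc3c(cc(Br)cc3C(C)(C)C)C(C)(C)C)Oc3c(cc(Br)cc3C(C)(C)C)C(C)(C)C)[C@@H](Br)C(C)(C)[C@]12CCC(C)=C(Br)C2 | intermediate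
25 | exocyclic-methylene trans-bromohydrin (3S,4S,6S) | C=C1C[C@H](O)[C@@H](Br)C(C)(C)[C@]12CCC(C)=C(Br)C2 | intermediate
26 | CNP0268938.1 (3S,4S,6S) | CC1=C[C@H](O)[C@@H](Br)C(C)(C)[C@]12CCC(C)=C(Br)C2 | target

## Step count

Total step count: 17. Longest linear sequence: 17 steps (1 to 26).

## Steps most likely to fail

**Step 16.**
- What may go wrong:
  - The closure may run through the closed transition state with axial oxygen and set C3 the wrong way.
  - The bromo aldehyde may enolise and lose its C4 configuration, or lose HBr.
  - The developing C1 cation may trigger a 1,2-shift from C6.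
- The fallback sets out from 23 and comes back at 26, and it uses only known reaction types.
  - Vinylmagnesium bromide (THF, −78 °C, cold quench) adds to 23 to give the vinyl carbinol F1 as C3 epimers.
  - Dess–Martin oxidation gives the α-bromo vinyl ketone F2.
  - Corey–Bakshi–Shibata reduction with the (R)-methyl oxazaborolidine and catecholborane (toluene, −78 °C) gives the (3S,4S)-bromohydrin diene F3. The catalyst reads the large bromoalkyl arm against the small vinyl arm, and polar Felkin–Anh control points the same way.
  - Ring-closing metathesis with the second-generation Grubbs catalyst (toluene, 60 °C) joins the isopropenyl and vinyl groups as C1=C2.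
- Ring A is then closed at the alkene, C3 stands under reagent control, and no alkene shift is needed.

**Step 15.**
- What may go wrong:
  - Enamine formation at the neopentyl-type aldehyde may be slow.
  - The catalyst may be mismatched with C6.
  - Bromine may be transferred to the isopropenyl group.
  - Configuration at C4 may erode during isolation.
- The fallback sets out from 22 and comes back at 23, and it replaces catalyst control by an auxiliary.
  - Pinnick oxidation gives the carboxylic acid F4.
  - DCC/DMAP coupling with (S)-4-benzyloxazolidin-2-one gives the N-acyl oxazolidinone F5.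
  - n-Bu2BOTf and i-Pr2NEt (CH2Cl2, −78 °C) give the dibutylboron enolate F6.
  - NBS brominates F6 from the face away from the benzyl group to give the (4S)-α-bromo imide F7.
  - LiBH4 (Et2O, MeOH, 0 °C) releases the bromo alcohol F8, which can be purified and stored.
  - Dess–Martin oxidation just before the cyclisation gives 23.

**Step 6.**
- What may go wrong:
  - Discrimination between the two faces of the ketene acetal may be incomplete.
  - A sluggish [3,3] shift between two fully substituted carbons may let the ketene acetal revert to ester.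
- The fallback sets out from 12 (as a mixture of C6 epimers) and comes back at 15. It sorts the isomers chemically instead of relying on selectivity.
  - Bu4NF gives the hydroxy acid F9.
  - DCC/DMAP at high dilution closes only the isomer with carboxyl and C8–OH cis to the bridged γ-lactone F10. The trans hydroxy acid stays acidic and is washed out with aqueous NaHCO3.
  - MeLi (1.1 equiv, Et2O, −78 °C) opens the hindered lactone once to the hydroxy ketone F11.
  - Excess Tebbe reagent methylenates F11 to 15.

## Further compounds

F1 | step 16 | vinyl carbinol (C3 epimers, 4S,6S) | C=CC(O)[C@@H](Br)C(C)(C)[C@@]1(C(C)=C)CCC(C)=C(Br)C1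
F2 | step 16 | α-bromo vinyl ketone (4S,6S) | C=CC(=O)[C@@H](Br)C(C)(C)[C@@]1(C(C)=C)CCC(C)=C(Br)C1
F3 | step 16 | (3S,4S)-bromohydrin diene | C=C[C@H](O)[C@@H](Br)C(C)(C)[C@@]1(C(C)=C)CCC(C)=C(Br)C1
F4 | step 15 | carboxylic acid from 22 | OC(=O)CC(C)(C)[C@@]1(C(C)=C)CCC(C)=C(Br)C1
F5 | step 15 | N-acyl oxazolidinone | O=C1OC[C@H](Cc2ccccc2)N1C(=O)CC(C)(C)[C@@]3(C(C)=C)CCC(C)=C(Br)C3
F6 | step 15 | dibutylboron enolate (Z) | CCCCB(CCCC)O/C(=C\C(C)(C)[C@@]3(C(C)=C)CCC(C)=C(Br)C3)N1[C@@H](Cc2ccccc2)COC1=O
F7 | step 15 | (4S)-α-bromo imide | O=C1OC[C@H](Cc2ccccc2)N1C(=O)[C@@H](Br)C(C)(C)[C@@]3(C(C)=C)CCC(C)=C(Br)C3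
F8 | step 15 | bromo alcohol (4S,6S) | OC[C@@H](Br)C(C)(C)[C@@]1(C(C)=C)CCC(C)=C(Br)C1
F9 | step 6 | hydroxy acid (6R,8R) | OC(=O)[C@]1(C(C)(C)C=C)CC=C(C)[C@H](O)C1
F10 | step 6 | bridged γ-lactone | O=C1O[C@@H]2C[C@@]1(C(C)(C)C=C)CC=C2C
F11 | step 6 | hydroxy ketone (6R,8R) | CC(=O)[C@]1(C(C)(C)C=C)CC=C(C)[C@H](O)C1
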